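**Retrosynthetic overview**
- Ring C is made last and in one operation. C2–C3 and C4–C4a are cut together (retro formal [4+2], oxa-Povarov type). This leads back to an O-aryl oxocarbenium ion O1=C2, stored as an O-aryl O-pivaloyl acetal of 4-silyloxybenzaldehyde, and to ketene diethyl acetal, whose two carbons become C3 and C4 at the ketone oxidation level.
- Enabling feature: C4a is the only unsubstituted carbon of ring A and lies ortho to O1 and to the C5 oxygen. With C8a, O1 and the cationic C2 it forms a 2-oxadiene that can close on the ketene acetal at this one carbon only, while a chiral counteranion sets C2.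
- Ring A enters as the C2v-symmetric 5-methoxy-4,6-diprenylresorcinol (one OH becomes O1, the other the C5 hydroxyl). Both prenyl groups come from a double aromatic Claisen rearrangement on methyl 2,6-dihydroxy-4-methoxybenzoate, whose ester blocks the future C4a and is then lost as CO2.
- Order of ring formation: rings A and B are bought as benzene rings; ring C is the only ring formed (step 8); the two silyl ethers are removed last.

Key step: step 8

Remark: the given SMILES describes the (2S)-flavanone; the sense of induction of the chiral acid in step 8 cannot be derived with certainty, so the catalyst antipode is taken as the one that gives (2S).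

**Route**

Step 1
Reactants: 1 methyl 2,4,6-trihydroxybenzoate
Product: 2 methyl 2,6-dihydroxy-4-methoxybenzoate
Conditions: Me2SO4 (1.05 equiv), K2CO3 (1.1 equiv), acetone, 0 °C → rt
Reagents that add atoms: dimethyl sulfate, COS(=O)(=O)OC
Why: Williamson-type O-methylation; the 4-OH (para to the ester and not hydrogen-bonded to it) is the most acidic and most accessible phenol, so one equivalent of base and of dimethyl sulfate should methylate it before the two chelated ortho phenols.

Step 2
Reactants: 2 methyl 2,6-dihydroxy-4-methoxybenzoate; 3 3-chloro-3-methylbut-1-yne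
Product: 4 methyl 4-methoxy-2,6-bis[(2-methylbut-3-yn-2-yl)oxy]benzoate
Conditions: 3 (3 equiv), DBU (3 equiv), CuCl2·2H2O (1 mol %), MeCN, 0 °C → rt
Reagents that add atoms: none
Why: Copper-catalysed propargylic etherification of phenols with a tertiary propargylic chloride, the standard entry to aryl 1,1-dimethylpropargyl ethers; DBU breaks the hydrogen bonds of both ortho phenols to the ester so that both should react.

Step 3
Reactants: 4 methyl 4-methoxy-2,6-bis[(2-methylbut-3-yn-2-yl)oxy]benzoate
Product: 6 methyl 2,6-dihydroxy-4-methoxy-3,5-bis(3-methylbut-2-en-1-yl)benzoate, via bis(1,1-dimethylallyl) ether 5 (not isolated)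
Conditions: H2 (1 atm), Pd/CaCO3 poisoned with Pb(OAc)2 (Lindlar catalyst), quinoline, EtOAc, rt; filter, evaporate; xylenes, 130 °C
Reagents that add atoms: none
Why: Semihydrogenation followed by a twofold aromatic Claisen ([3,3]-sigmatropic) rearrangement; only the dienone formed at the unsubstituted ortho carbon (C3 or C5) can tautomerise to a phenol because the other ortho carbon carries the ester, and the allyl inversion turns each 1,1-dimethylallyl unit into a prenyl group, with no stereocentre formed.

Step 4
Reactants: 6 methyl 2,6-dihydroxy-4-methoxy-3,5-bis(3-methylbut-2-en-1-yl)benzoate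
Product: 8 5-methoxy-4,6-bis(3-methylbut-2-en-1-yl)benzene-1,3-diol, via benzoic acid 7 (not isolated)
Conditions: KOH (10 equiv), EtOH–H2O 1:1, 100 °C (sealed, argon); 0 °C, 2 M HCl to pH 4; 50 °C
Reagents that add atoms: water (as hydroxide), O (supplies one oxygen of the carboxyl group of 7; none of its heavy atoms stay in 8)
Why: Saponification and decarboxylation of the resulting 2,6-dihydroxybenzoic acid, which should lose CO2 readily by ipso-protonation through its keto tautomer as phloroglucinol carboxylic acids do; this unmasks the ring carbon that becomes C4a.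

Step 5
Reactants: 8 5-methoxy-4,6-bis(3-methylbut-2-en-1-yl)benzene-1,3-diol
Product: 9 5-[(tert-butyldimethylsilyl)oxy]-3-methoxy-2,4-bis(3-methylbut-2-en-1-yl)phenol
Conditions: TBSCl (1.0 equiv), imidazole (2.0 equiv), DMF, 0 °C
Reagents that add atoms: tert-butyldimethylsilyl chloride, CC(C)(C)[Si](C)(C)Cl
Why: Silylation of one of two equivalent phenols; the outcome is statistical, so one equivalent of TBSCl is used and recovered 8 and the bis-silyl ether (returned to 8 with fluoride) are to be recycled.

Step 6
Reactants: 10 4-[(tert-butyldimethylsilyl)oxy]benzaldehyde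
Product: 11 chloro{4-[(tert-butyldimethylsilyl)oxy]phenyl}methyl 2,2-dimethylpropanoate (racemic)
Conditions: t-BuCOCl (1.1 equiv), ZnCl2 (2 mol %), CH2Cl2, 0 °C → rt; used as the crude solution
Reagents that add atoms: pivaloyl chloride, CC(C)(C)C(=O)Cl
Why: ZnCl2-catalysed addition of an acyl chloride across the aldehyde C=O (known formation of α-chloroalkyl esters); pivaloyl is chosen because its carbonyl should resist attack by the phenoxide in step 7.

Step 7
Reactants: 9 5-[(tert-butyldimethylsilyl)oxy]-3-methoxy-2,4-bis(3-methylbut-2-en-1-yl)phenol; 11 chloro{4-[(tert-butyldimethylsilyl)oxy]phenyl}methyl 2,2-dimethylpropanoate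
Product: 12 {5-[(tert-butyldimethylsilyl)oxy]-3-methoxy-2,4-bis(3-methylbut-2-en-1-yl)phenoxy}{4-[(tert-butyldimethylsilyl)oxy]phenyl}methyl 2,2-dimethylpropanoate (racemic)
Conditions: NaH (1.05 equiv), THF, 0 °C; 11 (1.2 equiv), −40 → 0 °C; aq. NaHCO3; Et3N-deactivated silica
Reagents that add atoms: none
Why: Acyloxyalkylation of a phenoxide (O-alkylation with an α-chloroalkyl ester, SN1-like through the benzylic acyloxycarbenium ion), in which the hard sodium phenoxide oxygen should react faster than ring carbon; the new acetal centre is racemic, which does not matter because it is planarised in step 8.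

Step 8
Reactants: 12 {5-[(tert-butyldimethylsilyl)oxy]-3-methoxy-2,4-bis(3-methylbut-2-en-1-yl)phenoxy}{4-[(tert-butyldimethylsilyl)oxy]phenyl}methyl 2,2-dimethylpropanoate; 13 1,1-diethoxyethene (ketene diethyl acetal)
Product: 15 (2S)-5-[(tert-butyldimethylsilyl)oxy]-2-{4-[(tert-butyldimethylsilyl)oxy]phenyl}-7-methoxy-6,8-bis(3-methylbut-2-en-1-yl)-2,3-dihydro-4H-chromen-4-one, via diethyl ketal 14 (not isolated)
Conditions: 13 (3 equiv), chiral imidodiphosphorimidate acid (IDPi; two 3,3'-bis[3,5-bis(trifluoromethyl)phenyl]-BINOL phosphorus units, both of the sense that gives (2S)-15, joined through N, each P=NSO2CF3; 5 mol %), PhMe, −78 → −30 °C; Et3N; 0.5 M aq. oxalic acid, THF, 0 °C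
Reagents that add atoms: water, O
Why: Proposed new method: the chiral acid (or the diethoxycarbenium ion it forms with 13) removes pivalate from 12, which gives a contact ion pair of the O-aryl oxocarbenium ion (O1=C2) with the chiral anion; the CH2 carbon of 13 adds to C2 (bond C2–C3), the diethoxycarbenium ion so formed at C4 is attacked by ring carbon C4a (bond C4–C4a), loss of the C4a proton gives ketal 14 and the aqueous acid work-up unmasks ketone 15. The closest known reactions are the oxa-Povarov reaction (stepwise formal [4+2] cycloaddition of cationic aryl 2-oxadienes with alkenes under achiral Lewis acids) and IDPi-catalysed enantioselective additions of silyl ketene acetals to oxocarbenium ions released from lactol acetates; new are their union, the acyclic O-aryl oxocarbenium ion and a ketene acetal as the 2π partner, which brings C4 in at the ketone oxidation level. Ring C is closed in Friedel–Crafts mode, 6-exo-trig with respect to the C4=O+ bond of the diethoxycarbenium ion, and because C4 carries two equal ethoxy groups C2 is the only stereocentre formed. C2 is set in the first C–C bond formation by the confined chiral counteranion, which leaves one face of the oxocarbenium ion open to 13; which catalyst antipode leads to (2S) has to be fixed in a first screen. The step needs ionisation by loss of pivalate and not of the aryloxide (the carboxylate is the better leaving group and leaves the better stabilised cation), addition of 13 faster than Prins attack of the C8 prenyl alkene on C2 (13 is the far stronger π-nucleophile and is present in excess when the cation forms) and ring closure at one carbon only (C4a is the single unsubstituted carbon of ring A, ortho to O1 and to the C5 silyloxy group). The second equivalent of 13 takes up the pivalic acid as ethyl pivalate and ethyl acetate, so that no free acid builds up beside the prenyl groups and silyl ethers.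

Step 9
Reactants: 15 (2S)-5-[(tert-butyldimethylsilyl)oxy]-2-{4-[(tert-butyldimethylsilyl)oxy]phenyl}-7-methoxy-6,8-bis(3-methylbut-2-en-1-yl)-2,3-dihydro-4H-chromen-4-one
Product: 16 (2S)-5-hydroxy-2-(4-hydroxyphenyl)-7-methoxy-6,8-bis(3-methylbut-2-en-1-yl)-2,3-dihydro-4H-chromen-4-one
Conditions: TBAF (2.5 equiv), AcOH (2.5 equiv), THF, 0 °C
Reagents that add atoms: none
Why: Fluoride-induced cleavage of both aryl silyl ethers; the acetic acid buffer keeps the medium non-basic so that the flavanone should not open to the chalcone (which would racemise C2) and the prenyl groups remain untouched.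

**Compound list**

1 | methyl 2,4,6-trihydroxybenzoate | COC(=O)c1c(O)cc(O)cc1O | starting material
2 | methyl 2,6-dihydroxy-4-methoxybenzoate | COC(=O)c1c(O)cc(OC)cc1O | intermediate
3 | 3-chloro-3-methylbut-1-yne | CC(C)(Cl)C#C | starting material
4 | methyl 4-methoxy-2,6-bis[(2-methylbut-3-yn-2-yl)oxy]benzoate | COC(=O)c1c(OC(C)(C)C#C)cc(OC)cc1OC(C)(C)C#C | intermediate
5 | methyl 4-methoxy-2,6-bis[(2-methylbut-3-en-2-yl)oxy]benzoate | COC(=O)c1c(OC(C)(C)C=C)cc(OC)cc1OC(C)(C)C=C | intermediate
6 | methyl 2,6-dihydroxy-4-methoxy-3,5-bis(3-methylbut-2-en-1-yl)benzoate | COC(=O)c1c(O)c(CC=C(C)C)c(OC)c(CC=C(C)C)c1O | intermediate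
7 | 2,6-dihydroxy-4-methoxy-3,5-bis(3-methylbut-2-en-1-yl)benzoic acid (formed as its potassium salt) | OC(=O)c1c(O)c(CC=C(C)C)c(OC)c(CC=C(C)C)c1O | intermediate
8 | 5-methoxy-4,6-bis(3-methylbut-2-en-1-yl)benzene-1,3-diol | COc1c(CC=C(C)C)c(O)cc(O)c1CC=C(C)C | intermediate
9 | 5-[(tert-butyldimethylsilyl)oxy]-3-methoxy-2,4-bis(3-methylbut-2-en-1-yl)phenol | COc1c(CC=C(C)C)c(O)cc(O[Si](C)(C)C(C)(C)C)c1CC=C(C)C | intermediate
10 | 4-[(tert-butyldimethylsilyl)oxy]benzaldehyde | O=Cc1ccc(O[Si](C)(C)C(C)(C)C)cc1 | starting material
11 | chloro{4-[(tert-butyldimethylsilyl)oxy]phenyl}methyl 2,2-dimethylpropanoate (racemic) | CC(C)(C)C(=O)OC(Cl)c1ccc(O[Si](C)(C)C(C)(C)C)cc1 | intermediate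
12 | {5-[(tert-butyldimethylsilyl)oxy]-3-methoxy-2,4-bis(3-methylbut-2-en-1-yl)phenoxy}{4-[(tert-butyldimethylsilyl)oxy]phenyl}methyl 2,2-dimethylpropanoate (racemic) | CC(C)(C)C(=O)OC(Oc1cc(O[Si](C)(C)C(C)(C)C)c(CC=C(C)C)c(OC)c1CC=C(C)C)c1ccc(O[Si](C)(C)C(C)(C)C)cc1 | intermediate
13 | 1,1-diethoxyethene (ketene diethyl acetal) | C=C(OCC)OCC | starting material
14 | (2S)-5-[(tert-butyldimethylsilyl)oxy]-2-{4-[(tert-butyldimethylsilyl)oxy]phenyl}-4,4-diethoxy-7-methoxy-6,8-bis(3-methylbut-2-en-1-yl)-3,4-dihydro-2H-chromene | COc1c(CC=C(C)C)c(O[Si](C)(C)C(C)(C)C)c2c(c1CC=C(C)C)O[C@H](c1ccc(O[Si](C)(C)C(C)(C)C)cc1)CC2(OCC)OCC | intermediate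
15 | (2S)-5-[(tert-butyldimethylsilyl)oxy]-2-{4-[(tert-butyldimethylsilyl)oxy]phenyl}-7-methoxy-6,8-bis(3-methylbut-2-en-1-yl)-2,3-dihydro-4H-chromen-4-one | COc1c(CC=C(C)C)c(O[Si](C)(C)C(C)(C)C)c2c(c1CC=C(C)C)O[C@H](c1ccc(O[Si](C)(C)C(C)(C)C)cc1)CC2=O | intermediate
16 | (2S)-5-hydroxy-2-(4-hydroxyphenyl)-7-methoxy-6,8-bis(3-methylbut-2-en-1-yl)-2,3-dihydro-4H-chromen-4-one | COc1c(CC=C(C)C)c(O)c2c(c1CC=C(C)C)O[C@H](c1ccc(O)cc1)CC2=O | target

**Step count and risks**

Total step count: 9. Longest linear sequence: 8 steps (steps 1, 2, 3, 4, 5, 7, 8, 9).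

Steps most likely to fail:

1. Step 8 (proposed new method). What may go wrong:
- Prins attack of the C8 prenyl alkene on the oxocarbenium carbon before 13 adds.
- Slow closure of the open diethoxycarbenium ion, which can then shed the phenol by elimination or revert and so erode the enantiomeric purity.
- Acid-induced oligomerisation of 13.
- Poor facial selectivity.

Fallback with known chemistry, setting out from 8 and coming back at 15: 8 is converted into its bis(methoxymethyl) ether F1 (MOMCl, iPr2NEt, CH2Cl2). Directed lithiation of the one remaining ring C–H between the two OMOM groups (n-BuLi, THF, 0 °C) and acylation with N-methoxy-N-methylacetamide gives the acetophenone F2. Condensation with N,N-dimethylformamide dimethyl acetal (PhMe, 100 °C) gives the enaminone F3, and HCl in MeOH removes both MOM groups and closes the pyranone ring to the 5-hydroxychromone F4. Silylation (TBSOTf, 2,6-lutidine) gives the 5-silyloxychromone F5. A known rhodium-catalysed asymmetric conjugate addition of 4-[(tert-butyldimethylsilyl)oxy]phenylboronic acid to F5 (Rh(acac)(C2H4)2, chiral diene or biaryl bisphosphine ligand of the antipode that gives (2S), dioxane–water) then gives 15.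

2. Step 7. What may go wrong:
- Loss of the acyloxy acetal by ionisation or hydrolysis during isolation.
- Displacement of its pivalate by a second phenoxide.
- Acyl transfer to the phenoxide.

Fallback, setting out from 9 and 10 and coming back at 15, with a symmetric diaryl acetal in place of the acyloxy acetal: 10 is turned into tert-butyl[4-(dichloromethyl)phenoxy]dimethylsilane F6 ((COCl)2, Ph3PO (cat.), CHCl3). F6 with two equivalents of the sodium salt of 9 (NaH, DMF) gives the benzaldehyde diaryl acetal F7, a base-stable compound that should survive chromatography on basic alumina. In step 8, F7 takes the place of 12: either C–O bond ionises to the same O-aryl oxocarbenium ion, one equivalent of 9 is set free and recovered after the work-up, and the route is rejoined at 15 by way of 14.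

3. Step 4. What may go wrong:
- Hydroxide fails to add to an ester carbonyl flanked by two phenoxides.
- Forcing alkali or the acidic decarboxylation isomerises or cyclises the ortho-prenyl phenols.

Fallback, setting out from 6 and coming back at 8, by alkyl–oxygen cleavage instead of acyl substitution: LiI in pyridine at reflux attacks the unhindered ester methyl group (SN2) and gives the lithium salt of 7, which should lose CO2 on buffered acidification (pH 5, 40 °C) to give 8. No new compound is made.

**Further compounds**

F1 | step 8 | 3-methoxy-1,5-bis(methoxymethoxy)-2,4-bis(3-methylbut-2-en-1-yl)benzene | COCOc1cc(OCOC)c(CC=C(C)C)c(OC)c1CC=C(C)C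
F2 | step 8 | 1-[4-methoxy-2,6-bis(methoxymethoxy)-3,5-bis(3-methylbut-2-en-1-yl)phenyl]ethan-1-one | CC(=O)c1c(OCOC)c(CC=C(C)C)c(OC)c(CC=C(C)C)c1OCOC
F3 | step 8 | (E)-3-(dimethylamino)-1-[4-methoxy-2,6-bis(methoxymethoxy)-3,5-bis(3-methylbut-2-en-1-yl)phenyl]prop-2-en-1-one | CN(C)/C=C/C(=O)c1c(OCOC)c(CC=C(C)C)c(OC)c(CC=C(C)C)c1OCOC
F4 | step 8 | 5-hydroxy-7-methoxy-6,8-bis(3-methylbut-2-en-1-yl)-4H-chromen-4-one | COc1c(CC=C(C)C)c(O)c2c(=O)ccoc2c1CC=C(C)C
F5 | step 8 | 5-[(tert-butyldimethylsilyl)oxy]-7-methoxy-6,8-bis(3-methylbut-2-en-1-yl)-4H-chromen-4-one | COc1c(CC=C(C)C)c(O[Si](C)(C)C(C)(C)C)c2c(=O)ccoc2c1CC=C(C)C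
F6 | step 7 | tert-butyl[4-(dichloromethyl)phenoxy]dimethylsilane | ClC(Cl)c1ccc(O[Si](C)(C)C(C)(C)C)cc1
F7 | step 7 | bis{5-[(tert-butyldimethylsilyl)oxy]-3-methoxy-2,4-bis(3-methylbut-2-en-1-yl)phenyl} acetal of 4-[(tert-butyldimethylsilyl)oxy]benzaldehyde | C(Oc1cc(O[Si](C)(C)C(C)(C)C)c(CC=C(C)C)c(OC)c1CC=C(C)C)(Oc1cc(O[Si](C)(C)C(C)(C)C)c(CC=C(C)C)c(OC)c1CC=C(C)C)c1ccc(O[Si](C)(C)C(C)(C)C)cc1
F0 | step 4 | none | none
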